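## Retrosynthetic overview
1. Target 10 ⇒ oxolane quinone methide 9 + H2O (1,6-addition at C7'). 9 ⇒ the 8–8'-linked erythro bis(quinone methide), closed by O9' on C7. These are the two events that follow coniferyl/caffeyl 8–8' coupling in the plant.
2. The bis(quinone methide) is stored as cis-cyclobutane diol 7, with the C7–C7' bond as the lock. It is released by oxidising only the catechol.
3. 7 ⇒ macrocyclic beta-truxinate 6 ⇒ intramolecular head-to-head [2+2] of mixed diester 5.
4. 5 ⇒ ferulic acid 1 + caffeic acid 4 + butane-1,3-diol 2, by two Mitsunobu esterifications without protecting groups.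
5. Ring order: cyclobutane (temporary, carries C8/C8') → oxolane (last step, sets C7 and C7').

Assumption: lignan numbering is used (ring A = guaiacyl half with C7–C9, ring B = catechol half with C7'–C9'), and the enantiomer of diol 2 that furnishes the (8R,8'S) cyclobutane in step 3 is the one used.

## Route

Step 1
Reactants: 1 ferulic acid; 2 butane-1,3-diol (the single enantiomer that gives the drawn cyclobutane configuration of 6)
Product: 3 3-hydroxybutyl (E)-ferulate
Conditions: PPh3, DIAD, 2 (3 equiv), THF, 0 °C to rt
Reagents that add atoms: none
Why: Mitsunobu esterification, in which the carboxylic acid (far more acidic than the phenol) is the only competent pronucleophile and the unhindered primary hydroxyl of the excess diol is activated much faster than the secondary one, so the carbinol stereocentre is untouched.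

Step 2
Reactants: 3 3-hydroxybutyl (E)-ferulate; 4 caffeic acid
Product: 5 4-[(E)-feruloyloxy]butan-2-yl (E)-caffeate
Conditions: PPh3, DIAD, THF, 0 °C to rt
Reagents that add atoms: none
Why: A second Mitsunobu esterification, again chemoselective for CO2H over phenol and catechol OH, runs by SN2 displacement of the secondary oxyphosphonium ion and so inverts the carbinol centre.

Step 3
Reactants: 5 4-[(E)-feruloyloxy]butan-2-yl (E)-caffeate
Product: 6 macrocyclic heterodimeric beta-truxinate (7S,8R,8'S,7'R)
Conditions: hv (350 nm, Pyrex), degassed H2O–MeCN 3:1, 1 mM, 5 °C; chromatography to remove the minor diastereomer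
Reagents that add atoms: none
Why: Proposed new method: direct excitation of the folded, pi-stacked conformer gives a suprafacial head-to-head syn [2+2] photocycloaddition (closest known types: propane-1,3-diyl dicinnamates and template-bound mixed cinnamates giving beta-truxinates, and pentane-2,4-diol-tethered diastereodifferentiating photocycloadditions); the nine-membered tether forces C9 and C9' cis, and the fold with the methyl group anti to the chain, the secondary ester C=O eclipsing the carbinol C–H and both enoates s-cis allows one stacking sense only, which, with the appropriate enantiomer of the tether, sets 8R and 8'S (plus the transient 7S and 7'R, each aryl trans to its neighbouring carbonyl).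

Step 4
Reactants: 6 macrocyclic heterodimeric beta-truxinate
Product: 7 [(1R,2S,3R,4S)-3-(3,4-dihydroxyphenyl)-4-(4-hydroxy-3-methoxyphenyl)cyclobutane-1,2-diyl]dimethanol
Conditions: LiAlH4 (6 equiv), THF, 0 °C to rt; then 1 M HCl
Reagents that add atoms: none
Why: Hydride reduction of both esters cleaves the acyl–oxygen bonds, releases the tether and does not touch the four cyclobutane stereocentres.

Step 5
Reactants: 7 cyclobutane diol
Product: 10 target (7S,8R,8'S,7'R)-7,9'-epoxylignan, via ortho-quinone 8 (not isolated), via oxolane quinone methide 9 (not isolated)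
Conditions: Ag2O (1.05 equiv), acetone–H2O 10:1, 0 °C to rt, dark, Ar; filter through Celite
Reagents that add atoms: water, O
Why: Proposed new method: Ag2O oxidises only the catechol (the guaiacol is harder to oxidise) to ortho-quinone 8, a vicinal donor–acceptor cyclobutane in which the ring A phenol pushes and the quinone pulls, so the strained C7–C7' bond breaks heterolytically (Grob-type) with C7 as the electrophilic quinone-methide terminus and C7' as a quinone-methide enolate; the C9' hydroxyl therefore closes first on C7 (5-exo 1,6-addition, aryl trans to C9, giving 7S) to form 9, the C9 hydroxyl cannot reach C7' because that would need a trans-fused bicyclo[3.3.0] system, and after protonation water adds 1,6 to C7' on the face flanked by C8, guided by a hydrogen bond to the C9 hydroxyl in the conformer with H8' eclipsing the quinoid ring (giving 7'R); the closest known reactions are the FeCl3-mediated oxidative ring opening of the bis-guaiacyl cyclobutane diol to the same oxolane type and the tautomerisation–hydration of 4-alkyl-ortho-quinones.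

## Compound list
1 | ferulic acid, (E)-3-(4-hydroxy-3-methoxyphenyl)prop-2-enoic acid | COc1cc(/C=C/C(O)=O)ccc1O | starting material
2 | butane-1,3-diol (one enantiomer; configuration of its carbinol centre not encoded in the SMILES of 2, 3, 5, 6, F5 and F6) | CC(O)CCO | starting material
3 | 3-hydroxybutyl (E)-ferulate | COc1cc(/C=C/C(=O)OCCC(C)O)ccc1O | intermediate
4 | caffeic acid, (E)-3-(3,4-dihydroxyphenyl)prop-2-enoic acid | OC(=O)/C=C/c1ccc(O)c(O)c1 | starting material
5 | 4-[(E)-feruloyloxy]butan-2-yl (E)-caffeate | COc1cc(/C=C/C(=O)OCCC(C)OC(=O)/C=C/c2ccc(O)c(O)c2)ccc1O | intermediate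
6 | macrocyclic heterodimeric beta-truxinate; cyclobutane cis-fused to the nine-membered dilactone, both aryls cis to each other and trans to the neighbouring carbonyl, (7S,8R,8'S,7'R) | O=C1OCCC(C)OC(=O)[C@H]2[C@H](c3ccc(O)c(O)c3)[C@H](c3ccc(O)c(OC)c3)[C@@H]12 | intermediate
7 | [(1R,2S,3R,4S)-3-(3,4-dihydroxyphenyl)-4-(4-hydroxy-3-methoxyphenyl)cyclobutane-1,2-diyl]dimethanol | OC[C@@H]1[C@@H](c2ccc(O)c(OC)c2)[C@@H](c2ccc(O)c(O)c2)[C@@H]1CO | intermediate
8 | ortho-quinone of 7 (ring B oxidised to the 3',4'-dione) | OC[C@@H]1[C@@H](c2ccc(O)c(OC)c2)[C@@H](C2=CC(=O)C(=O)C=C2)[C@@H]1CO | intermediate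
9 | (7S,8R,8'S)-oxolane carrying the ring B 3'-hydroxy-para-quinone methide at C8' (geometry of the exocyclic C7'=C1' bond not defined) | COc1cc([C@H]2OC[C@@H](C=C3C=CC(=O)C(O)=C3)[C@@H]2CO)ccc1O | intermediate
10 | 4-[(R)-hydroxy{(3S,4R,5S)-5-(4-hydroxy-3-methoxyphenyl)-4-(hydroxymethyl)oxolan-3-yl}methyl]benzene-1,2-diol | COc1cc([C@H]2OC[C@@H]([C@@H](O)c3ccc(O)c(O)c3)[C@@H]2CO)ccc1O | target

## Step count and weak points
Total steps: 5. Longest linear sequence: 5.

**Step 5** could fail through wrong regiochemistry of ring closure, a C7' epimer mixture, or over-oxidation of the product catechol.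
- The fallback sets out from 7 and comes back at 10.
- The two CH2OH groups of 7 are pseudo-enantiotopic, so a lipase that desymmetrises the meso parent (screened with vinyl acetate in MTBE) should acylate only one of them. This gives the C9 monoacetate F1.
- With the rival nucleophile blocked, the cyclobutane is opened under the phenol-oxidation conditions known for the bis-guaiacyl series (FeCl3·6H2O, acetone–water). This gives the 9-O-acetyl target F2.
- K2CO3 in MeOH removes the acetate and gives 10.

**Step 3** could fail because E/Z isomerisation outruns cycloaddition, or because tether control is poor.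
- The fallback sets out from 1 and 4 and comes back at 7.
- The free acids are irradiated together in water inside cucurbit[8]uril, which packs two cinnamates head-to-head and syn.
- The heterodimer is separated from the two homodimers and resolved by crystallising its salt with 1-phenylethylamine, using the enantiomer that brings down the required acid. This gives the (7S,8R,8'S,7'R)-heterodimeric beta-truxinic acid F3.
- BH3·THF reduces F3 to 7.

**Step 2** could fail because a hindered secondary alcohol meets an unprotected catechol acid under Mitsunobu conditions.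
- The fallback sets out from 4 and 3 and comes back at 7.
- 4 is peracetylated (Ac2O, pyridine) to di-O-acetylcaffeic acid F4.
- F4 is coupled with 3 under Mitsunobu conditions to give the diacetylated mixed diester F5.
- F5 is irradiated as in step 3 to give the diacetylated macrocyclic beta-truxinate F6.
- LiAlH4 then removes tether and acetates together to give 7.

## Further compounds
F1 | step 5 | C9 monoacetate of cyclobutane diol 7 | CC(=O)OC[C@@H]1[C@@H](c2ccc(O)c(OC)c2)[C@@H](c2ccc(O)c(O)c2)[C@@H]1CO
F2 | step 5 | 9-O-acetyl target | COc1cc([C@H]2OC[C@@H]([C@@H](O)c3ccc(O)c(O)c3)[C@@H]2COC(C)=O)ccc1O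
F3 | step 3 | (7S,8R,8'S,7'R)-heterodimeric beta-truxinic acid | OC(=O)[C@@H]1[C@@H](c2ccc(O)c(OC)c2)[C@@H](c2ccc(O)c(O)c2)[C@@H]1C(O)=O
F4 | step 2 | di-O-acetylcaffeic acid | CC(=O)Oc1ccc(/C=C/C(O)=O)cc1OC(C)=O
F5 | step 2 | diacetylated mixed diester | COc1cc(/C=C/C(=O)OCCC(C)OC(=O)/C=C/c2ccc(OC(C)=O)c(OC(C)=O)c2)ccc1O
F6 | step 2 | diacetylated macrocyclic beta-truxinate | O=C1OCCC(C)OC(=O)[C@H]2[C@H](c3ccc(OC(C)=O)c(OC(C)=O)c3)[C@H](c3ccc(O)c(OC)c3)[C@@H]12
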